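## Structural features

The target joins two lignan units through a 5,5′-biaryl bond between two guaiacyl rings (ring A and ring B), each with a free phenol ortho to the axis. Ring A sits on C2 of an oxolane whose C3 carries CH2OH and whose C4 is a tertiary carbinol bearing a 3-hydroxy-4-methoxybenzyl group. C2, C3 and C4 are contiguous (2S,3R,4S), with the aryl group trans to CH2OH and the arylmethyl group cis to it. Ring B sits on C1 of a tetralin whose C2 carries CH2OH, whose C3 is a tertiary carbinol with a second CH2OH, and whose fused ring carries 6-OMe and 7-OH. C1, C2 and C3 are contiguous (all S), 1,2-trans, with the two CH2OH groups trans. Oxolane C2 and tetralin C1 are both para to a phenolic oxygen, so in acid the oxolane C2–O1 bond can ionise and be captured by the benzyl ring on C4, turning the oxolane into a second tetralin. The real difficulty is the two fully substituted carbinols, each set against a neighbouring CH centre, and the near-identical electron demand of the two halves in every acid step. The key step exploits the fact that the arylmethyl carbon on C4 lies on the face of the C3 CH2OH arm and is separated from C4 only by that CH2–O unit, so it can be delivered from a benzylic ether on the C3 CH2O oxygen to a C4 ketone.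

## Logic of the disconnections

40 is first traced back through protecting-group bonds only: five O–benzyl bonds give 39, and the ring A carbamate C–O bond gives 38. Hydrogenolysis and hydride cleavage are the mildest exits to a polyphenol, and every earlier step then runs on non-phenolic material. The demand is that hydrogenolysis spares the oxolane C2–O1 bond and that the carbamate survives every acid step before it.

In 38 the tetralin bond C1–C8a is cut (through 37) to give 36. C1 is para to the ring B oxygen and C8a is para to OMe, so this is the natural Friedel–Crafts bond; the carbocycle becomes an open chain and C1 needs no separate control. The demand is that only C1 ionises: ring B carries an alkoxy group, ring A the electron-poor carbamate, so the oxolane stays closed and the arylmethyl ring on C4 cannot attack C2.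

36 is cut at the C1–ring B bond into 24 and 34. This is the convergent cut; tetralin C2 and C3 are made on a small fragment. The forward step needs bromine–lithium exchange on 24 beside a carbamate and a tertiary alkoxide, and 34 must not epimerise.

24 goes back through 23 (one O–benzyl bond) to 22 by reconnecting the primary oxygen to the benzylic carbon of the C4 arylmethyl group. In 22 the C4 carbinol is a bridgehead of a cis-fused bicycle, so its configuration follows from ring fusion. The demand is that only the para-methoxybenzylic C–O bond of 22 is reduced.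

22 is cut at the bond between C4 and the benzylic carbon, giving 21. This removes the quaternary centre and one ring and leaves the arylmethyl group as a plain ether on oxygen. The forward step needs the excited ketone to abstract the benzylic hydrogen rather than fragment.

21 is cut at O1–C5 (20), then at C4–C5 (18, one-carbon homologation), then at the auxiliary (17), then at C2–C3 into 8 and 15. The trans ring corresponds to an anti aldol, so both stereocentres come from one auxiliary-controlled step. The demand is anti selectivity on the correct enolate face.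

8 is cut at the biaryl bond into 2 and 7; 2 comes from 1, and 7 from 3 through 4, 5 and 6. The coupling must consume the iodide and leave the bromide.

15 is cut at the N-acyl bond into 12 and 13; 12 is cut at the ether C–O bond into 9 and 10 (through 11), a conjugate addition.

34 goes back to 33 (C=C cleavage), 32 (acetal), 31 (C2–vinyl bond, epoxide opening with inversion), 30 (epoxide oxygen, reagent-controlled), then 26 and 28 (sp2–sp3 bond, through 29), and finally 25 and 27. The demand is a defined alkene geometry in 30, because it fixes C3 relative to C2.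

## Other disconnections considered

Alternative 1: The cut is the tetralin C1–C8a bond, made last by isomerisation. The precursor is the bis-oxolane A1, in which ring B also carries an oxolane with a guaiacylmethyl group and the isovanillyl phenol is a mesylate. Acid would ionise the C2–O1 bond of the guaiacylmethyl oxolane, and the ring carbon para to OMe would close the carbocycle to give A2. In its favour, the step needs no reagent beyond acid, no halogen handle and no organometallic coupling. Against it, both oxolanes of A1 are para-hydroxybenzylic ethers and both would ionise; the outcome rests on the mesylated ring being too poor a nucleophile, and that half can still epimerise at C2 by reversible opening. A1 also needs two oxolane constructions with different benzyl groups on one biaryl, and the mesylate must finally be removed beside four free phenols. Compared with the chosen plan, the end game is shorter and more atom-economical (better), and tetralin C1 is set exactly as in step 23 (equal). The cost is moved into the precursor, and the differentiation of the halves is kinetic, whereas the chosen plan fixes it with a carbamate. The chosen key step could supply both oxolanes of A1, so the two plans are complementary.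

Alternative 2: The cuts are the tetralin bonds C1–C2 and C3–C4. Thermal loss of SO2 from the sultine A3 would give an (E)-α-aryl ortho-quinodimethane that adds across C5=C6 of the dioxinone A4 to give A5. In its favour, two C–C bonds, the carbocycle and three contiguous stereocentres form in one convergent, non-acidic step, and the tert-butyl acetal shields one face. Against it, the regiochemistry depends on matching a 1-aryl diene with a β-alkoxyacrylate dienophile of modest reactivity, endo/exo selection must deliver 1,2-trans, and the sultine can rearrange to the less labile sulfone. Compared with steps 15–23 it makes more bonds and stereocentres per step (better) and avoids the acid problem (better). Its regio- and endo/exo control are less predictable than epoxide opening plus intramolecular Friedel–Crafts closure, and it does nothing for the oxolane C4 carbinol, which would still need the photochemical relay.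

Alternative 3: The cuts are C2–C3 and C1–aryl. A chiral Lewis acid, for instance a bisoxazoline complex of Cu(OTf)2, would activate the keto ester of A6; the tethered (E)-alkene would attack the ketone to close the ring, and the C1 cation would be captured by the para position of the phenol ring of A7 to give A8. In its favour, this is the shortest route to the tetralin, it is catalytic in the chiral element, and the biaryl enters without halogen–metal chemistry. Against it, arylpyruvates are largely enolised, the cyclisation can stop at an ene product, and one catalyst must control C3, C2 and C1. The capture at C1 is intermolecular, so para versus ortho attack and the face of the cation are not secured by the substrate. Compared with the chosen plan it is clearly better on step count (better) and forms the same C1 cation as step 23 (equal). The chosen plan traps that cation intramolecularly with a regiodefined arene and sets C2 and C3 stereospecifically. Like alternative 2, it leaves the oxolane untouched.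

Key step: step 12

Remark: 9, 13, 25 and 27 are taken as purchasable; the tartrate in step 18 follows the rule that L-(+)-tartrate gives (2S)-2,3-epoxy alcohols from primary allylic alcohols.
Remark: the configurations of 21 and 22 were checked atom by atom against 40 and agree; the only design change to the photoprecursor is an N,N-diethylcarbamate on ring A in place of an aryl ester, which would be at risk in steps 9 and 22 and whose replacement by an ether would leave the oxolane open to acid in step 23.

Abbreviations: ArA = 2′-(benzyloxy)-5′-bromo-2-(diethylcarbamoyloxy)-3,3′-dimethoxybiphenyl-5-yl; Iv = 3-(benzyloxy)-4-methoxyphenyl; Va = 4-(benzyloxy)-3-methoxyphenyl.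

## Steps

Step 1
Reactants: 1 5-iodovanillin
Product: 2 4-formyl-2-iodo-6-methoxyphenyl N,N-diethylcarbamate
Conditions: Et2NCOCl, K2CO3, MeCN, 80 °C
Reagents that add atoms: N,N-diethylcarbamoyl chloride, CCN(CC)C(Cl)=O
Why: O-carbamoylation of the phenoxide; the carbamate resists hydroperoxide, aryllithium at −78 °C and acid, and keeps ring A electron-poor so the oxolane C2–O1 bond is later neither reduced nor ionised.

Step 2
Reactants: 3 4-bromo-2-methoxyphenol
Product: 4 4-bromo-2-iodo-6-methoxyphenol
Conditions: I2, morpholine, MeOH/CH2Cl2, 0 → 23 °C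
Reagents that add atoms: iodine, II
Why: Electrophilic aromatic iodination; the para position is blocked by bromine and the amine holds the phenol partly as phenoxide, so iodine should enter ortho to OH.

Step 3
Reactants: 4 4-bromo-2-iodo-6-methoxyphenol
Product: 5 2-(benzyloxy)-5-bromo-1-iodo-3-methoxybenzene
Conditions: BnBr, K2CO3, DMF, 23 °C
Reagents that add atoms: benzyl bromide, BrCc1ccccc1
Why: Williamson etherification of the phenoxide; benzyl is kept to the end and makes ring B the electron-rich ring.

Step 4
Reactants: 5 2-(benzyloxy)-5-bromo-1-iodo-3-methoxybenzene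
Product: 7 2-[2-(benzyloxy)-5-bromo-3-methoxyphenyl]-4,4,5,5-tetramethyl-1,3,2-dioxaborolane, via arylmagnesium chloride 6 (not isolated)
Conditions: i-PrMgCl·LiCl, THF, −40 °C; then i-PrOB(pin), −40 → 23 °C
Reagents that add atoms: 2-isopropoxy-4,4,5,5-tetramethyl-1,3,2-dioxaborolane, CC(C)OB1OC(C)(C)C(C)(C)O1
Why: Iodine–magnesium exchange is far faster at C–I than at C–Br, and the aryl Grignard reagent is trapped by the borate ester (borylation).

Step 5
Reactants: 2 4-formyl-2-iodo-6-methoxyphenyl N,N-diethylcarbamate; 7 the aryl boronate of step 4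
Product: 8 2′-(benzyloxy)-5′-bromo-5-formyl-3,3′-dimethoxybiphenyl-2-yl N,N-diethylcarbamate (ArA–CHO)
Conditions: Pd(PPh3)4 (5 mol %), K3PO4, dioxane/H2O, 70 °C
Reagents that add atoms: none
Why: Suzuki–Miyaura coupling; oxidative addition into the C–I bond of the electron-poor aldehyde ring is much faster than into the C–Br bond of the electron-rich partner, so the bromide should survive as the later handle.

Step 6
Reactants: 9 [3-(benzyloxy)-4-methoxyphenyl]methanol (Iv–CH2OH); 10 methyl acrylate
Product: 12 3-{[3-(benzyloxy)-4-methoxyphenyl]methoxy}propanoic acid, via methyl ester 11 (not isolated)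
Conditions: KOtBu (10 mol %), THF, 0 → 23 °C; then LiOH, H2O, 23 °C; HCl to pH 3
Reagents that add atoms: lithium hydroxide, [Li+].[OH-]
Why: Base-catalysed oxa-Michael addition of the benzylic alkoxide followed by saponification in the same flask; ester hydrolysis is faster than retro-addition at room temperature.

Step 7
Reactants: 12 the propanoic acid of step 6; 13 (S)-4-benzyloxazolidin-2-one
Product: 15 (S)-4-benzyl-3-(3-{[3-(benzyloxy)-4-methoxyphenyl]methoxy}propanoyl)oxazolidin-2-one, via mixed pivalic anhydride 14 (not isolated)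
Conditions: t-BuCOCl, Et3N, THF, −20 °C; then 13, LiCl, 23 °C
Reagents that add atoms: none
Why: N-acylation of the oxazolidinone through a mixed anhydride; the nucleophile attacks the less hindered acyl carbon.

Step 8
Reactants: 8 ArA–CHO; 15 the imide of step 7
Product: 17 (S)-4-benzyl-3-[(2R,3S)-3-ArA-3-hydroxy-2-(Iv-methoxymethyl)propanoyl]oxazolidin-2-one, via silyl ether 16 (not isolated)
Conditions: MgCl2 (20 mol %), Et3N, Me3SiCl, EtOAc, 23 °C; then CF3CO2H, MeOH
Reagents that add atoms: none
Why: Magnesium-halide-catalysed anti-aldol of an N-acyloxazolidinone with a non-enolisable aromatic aldehyde; the chelated Z-enolate is attacked on the face away from the benzyl group of the (S)-auxiliary (the face used in enolate alkylation), which sets the α-carbon R, and the anti course sets the carbinol S; silylation of the aldolate drives turnover and the silyl ether is cleaved on work-up.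

Step 9
Reactants: 17 the anti-aldol adduct
Product: 18 (2R,3S)-3-ArA-3-hydroxy-2-(Iv-methoxymethyl)propanoic acid
Conditions: LiOH, H2O2, THF/H2O, 0 °C; Na2SO3; HCl to pH 3
Reagents that add atoms: hydrogen peroxide, OO
Why: Hydroperoxide cleaves the exocyclic imide carbonyl selectively (auxiliary removal) without touching the α-centre; the aryl carbamate and the bromide are inert.

Step 10
Reactants: 18 the β-hydroxy acid
Product: 20 (3R,4S)-4-ArA-1-diazo-4-hydroxy-3-(Iv-methoxymethyl)butan-2-one, via mixed carbonic anhydride 19 (not isolated)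
Conditions: i-BuOCOCl, N-methylmorpholine, THF, −20 °C; then CH2N2, Et2O, 0 °C
Reagents that add atoms: diazomethane, C=[N+]=[N-]
Why: Acylation of diazomethane by a mixed carbonic anhydride (first half of an Arndt–Eistert sequence); β-hydroxy acids are known to tolerate this activation at low temperature without hydroxyl protection.

Step 11
Reactants: 20 the diazoketone
Product: 21 (2S,3R)-2-ArA-3-(Iv-methoxymethyl)oxolan-4-one
Conditions: Rh2(OAc)4 (1 mol %), CH2Cl2, 23 °C, slow addition
Reagents that add atoms: none
Why: Intramolecular O–H insertion of the rhodium carbenoid into the benzylic hydroxyl closes the five-membered ring (O1–C5) under neutral conditions; C2 and C3 are untouched, and trans is also the thermodynamic arrangement at the enolisable C3.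

Step 12
Reactants: 21 the oxolan-4-one
Product: 22 (1S,5R,6S)-6-ArA-2-[3-(benzyloxy)-4-methoxyphenyl]-3,7-dioxabicyclo[3.3.0]octan-1-ol (C2 unassigned)
Conditions: hν (350 nm), degassed benzene (0.01 M), Pyrex, 23 °C
Reagents that add atoms: none
Why: Norrish–Yang photocyclisation: n→π* excitation of the C4 ketone gives an excited carbonyl whose oxygen abstracts a benzylic hydrogen from the O–CH2Ar group of the C3 side chain (a δ-hydrogen, 1,6-transfer through a seven-membered transition state). The resulting 1,5-biradical (C4 ketyl and α-alkoxybenzyl radical) combines to form the C4–CHAr bond. The closest known reaction type is δ-hydrogen abstraction and cyclisation of β-alkoxy ketones to oxolan-3-ols, which is established for 3-(arylmethoxymethyl)oxolan-4-ones giving bridgehead-hydroxy furofurans. The new ring is a five-membered oxolane closed by radical–radical coupling of the 1,5-biradical, and it can only be cis-fused to the existing oxolane. C4 is therefore controlled by the tether: the three-atom chain from C3 reaches only the face of C4 on which the C3 CH2O arm lies, so the new C–C bond is cis to that arm and the hydroxyl trans, as the target requires. The new benzylic centre is not controlled, which does not matter because it becomes CH2 in step 13. The step needs abstraction to win over Norrish α-cleavage and over quenching; the hydrogen is doubly activated (benzylic and α to oxygen), no γ-hydrogen can reach the carbonyl oxygen, and 350 nm light is absorbed by the ketone but not by the aryl bromide, the carbamate or the benzyl ethers. C2 and C3 are spectators.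

Step 13
Reactants: 22 the furofuranol
Product: 23 (2S,3R,4S)-2-ArA-4-(Iv-methyl)-3-(hydroxymethyl)oxolan-4-ol
Conditions: Et3SiH, BF3·OEt2, CH2Cl2, −78 → −40 °C; aq. NaHCO3
Reagents that add atoms: none
Why: Ionic hydrogenation: BF3 ionises the para-methoxybenzylic C–O bond and the silane delivers hydride, turning CHAr into CH2Ar and releasing the primary alcohol; the C2–O1 bond is spared because ring A carries the BF3-bound carbamate, and C4 is not involved.

Step 14
Reactants: 23 the diol
Product: 24 (2S,3R,4S)-2-ArA-3-[(benzyloxy)methyl]-4-(Iv-methyl)oxolan-4-ol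
Conditions: NaH, BnBr, Bu4NI (cat.), THF, 0 → 23 °C
Reagents that add atoms: benzyl bromide, BrCc1ccccc1
Why: Williamson etherification of the primary alkoxide; the tertiary hydroxyl is too hindered to compete, and the ether is removed in the final hydrogenolysis.

Step 15
Reactants: 25 [4-(benzyloxy)-3-methoxyphenyl]methanol (Va–CH2OH)
Product: 26 1-(benzyloxy)-4-(chloromethyl)-2-methoxybenzene
Conditions: SOCl2, CH2Cl2, 0 °C
Reagents that add atoms: thionyl chloride, O=S(Cl)Cl
Why: Chlorodehydroxylation of an electron-rich benzylic alcohol through its chlorosulfite; the chloride is used crude.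

Step 16
Reactants: 27 4-(benzyloxy)but-2-yn-1-ol
Product: 28 (Z)-4-(benzyloxy)-3-iodobut-2-en-1-ol
Conditions: NaAlH2(OCH2CH2OMe)2, THF, 0 °C; then I2, −78 → 0 °C
Reagents that add atoms: iodine, II
Why: Hydroxyl-directed trans-hydroalumination of the propargylic alcohol places aluminium on the distal carbon; iodinolysis with retention gives the (Z)-iodoalkenol.

Step 17
Reactants: 26 the benzylic chloride; 28 the iodoalkenol
Product: 30 (E)-4-(benzyloxy)-3-[4-(benzyloxy)-3-methoxybenzyl]but-2-en-1-ol, via benzylzinc chloride 29 (not isolated)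
Conditions: Zn, LiCl, THF, 23 °C; then 28, Pd(OAc)2 (2 mol %), SPhos (4 mol %), THF, 23 °C
Reagents that add atoms: none
Why: Zinc insertion into the benzylic chloride and Negishi coupling with the alkenyl iodide with retention of geometry, so the arylmethyl group ends cis to CH2OH; organozinc halides tolerate the free hydroxyl.

Step 18
Reactants: 30 the allylic alcohol
Product: 31 {(2R,3R)-3-[(benzyloxy)methyl]-3-[4-(benzyloxy)-3-methoxybenzyl]oxiran-2-yl}methanol
Conditions: Ti(OiPr)4 (10 mol %), D-(−)-diethyl tartrate (12 mol %), t-BuOOH, 4 Å molecular sieves, CH2Cl2, −20 °C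
Reagents that add atoms: tert-butyl hydroperoxide, CC(C)(C)OO
Why: Sharpless asymmetric epoxidation of a 3,3-disubstituted primary allylic alcohol; because the L-(+)-ester gives (2S)-epoxy alcohols, the D-(−)-ester is chosen for the (2R,3R)-epoxide, which fixes the future tetralin C3.

Step 19
Reactants: 31 the epoxy alcohol
Product: 32 (2S,3S)-4-(benzyloxy)-3-[4-(benzyloxy)-3-methoxybenzyl]-2-ethenylbutane-1,3-diol
Conditions: CH2=CHMgBr, CuI (30 mol %), THF, −40 → −10 °C; aq. NH4Cl
Reagents that add atoms: vinylmagnesium bromide, C=C[Mg]Br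
Why: Copper-catalysed SN2 opening of the epoxy alcohol at C2, the only epoxide carbon that is not fully substituted; inversion there sets the future tetralin C2 and leaves the tertiary carbinol.

Step 20
Reactants: 32 the diol
Product: 33 (4S,5S)-4-[(benzyloxy)methyl]-4-[4-(benzyloxy)-3-methoxybenzyl]-5-ethenyl-2,2-dimethyl-1,3-dioxane
Conditions: Me2C(OMe)2, pyridinium p-toluenesulfonate (cat.), CH2Cl2, 23 °C
Reagents that add atoms: 2,2-dimethoxypropane, COC(C)(C)OC
Why: Acid-catalysed transacetalisation of the 1,3-diol; the acetonide blocks retro-aldol cleavage and alkoxide formation in steps 21 and 22.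

Step 21
Reactants: 33 the vinyl dioxane
Product: 34 (4S,5S)-4-[(benzyloxy)methyl]-4-[4-(benzyloxy)-3-methoxybenzyl]-2,2-dimethyl-1,3-dioxane-5-carbaldehyde
Conditions: O3, CH2Cl2/MeOH, −78 °C (dosed to the end-point); then Me2S, −78 → 23 °C
Reagents that add atoms: ozone, [O-][O+]=O
Why: Ozonolysis with reductive work-up; the terminal alkene reacts far faster than the alkoxyarenes at −78 °C, and the neutral work-up avoids epimerisation of the α-centre.

Step 22
Reactants: 24 the bromo oxolane; 34 the aldehyde
Product: 36 secondary benzylic alcohol joining ring B (position 5′) through CH(OH) to C5 of the dioxane (both carbinol epimers), via aryllithium 35 (not isolated)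
Conditions: MeLi (1.05 equiv), THF, −78 °C; t-BuLi (2.1 equiv), −78 °C; then 34, −78 °C; aq. NH4Cl
Reagents that add atoms: none
Why: Deprotonation of the tertiary alcohol, bromine–lithium exchange and 1,2-addition of the aryllithium to the aldehyde; the carbamate has no ortho hydrogen and is inert at −78 °C, and the new carbinol configuration is irrelevant because it is ionised in step 23.

Step 23
Reactants: 36 the benzylic alcohol
Product: 38 (1S,2S,3S)-tetralin with 1-aryl (ring B), 2-CH2OH, 3-OH, 3-CH2OBn, 6-OMe, 7-OBn, ring A still carbamoylated, via tetralin acetonide 37 (not isolated)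
Conditions: CF3CO2H, CH2Cl2, −20 → 0 °C; then H2O/THF, 23 °C
Reagents that add atoms: none
Why: Intramolecular Friedel–Crafts alkylation: the para-benzyloxybenzylic cation at C1 is attacked by the ring carbon para to OMe (six-membered closure), and the aryl group takes the pseudo-equatorial position trans to the C2 substituent, which sets C1 as S; added water then hydrolyses the acetonide, and the oxolane survives because ring A still carries the carbamate.

Step 24
Reactants: 38 the carbamate
Product: 39 penta-O-benzyl ether of the target with ring A phenol free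
Conditions: LiAlH4, THF, 0 → 65 °C; aq. KNaC4H4O6
Reagents that add atoms: none
Why: Hydride reduction of the aryl carbamate releases the ring A phenol and N,N-diethylmethylamine; no other group is reducible.

Step 25
Reactants: 39 the pentabenzyl ether
Product: 40 target CNP0252244.1
Conditions: H2 (1 atm), Pd/C, EtOAc/MeOH, 23 °C
Reagents that add atoms: none
Why: Hydrogenolysis of the five benzyl ethers; benzyl aryl and benzyl alkyl ethers are cleaved much faster than the cyclic benzylic C2–O1 bond under neutral conditions, so the reaction is stopped at full debenzylation.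

## Compound list

1 | 5-iodovanillin | COc1cc(C=O)cc(I)c1O | starting material
2 | 4-formyl-2-iodo-6-methoxyphenyl N,N-diethylcarbamate | CCN(CC)C(=O)Oc1c(I)cc(C=O)cc1OC | intermediate
3 | 4-bromo-2-methoxyphenol | COc1cc(Br)ccc1O | starting material
4 | 4-bromo-2-iodo-6-methoxyphenol | COc1cc(Br)cc(I)c1O | intermediate
5 | 2-(benzyloxy)-5-bromo-1-iodo-3-methoxybenzene | COc1cc(Br)cc(I)c1OCc2ccccc2 | intermediate
6 | [2-(benzyloxy)-5-bromo-3-methoxyphenyl]magnesium chloride | COc1cc(Br)cc([Mg]Cl)c1OCc2ccccc2 | intermediate
7 | 2-[2-(benzyloxy)-5-bromo-3-methoxyphenyl]-4,4,5,5-tetramethyl-1,3,2-dioxaborolane | COc1cc(Br)cc(B2OC(C)(C)C(C)(C)O2)c1OCc3ccccc3 | intermediate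
8 | 2′-(benzyloxy)-5′-bromo-5-formyl-3,3′-dimethoxybiphenyl-2-yl N,N-diethylcarbamate | CCN(CC)C(=O)Oc1c(OC)cc(C=O)cc1-c2cc(Br)cc(OC)c2OCc3ccccc3 | intermediate
9 | [3-(benzyloxy)-4-methoxyphenyl]methanol | COc1ccc(CO)cc1OCc2ccccc2 | starting material
10 | methyl acrylate | C=CC(=O)OC | starting material
11 | methyl 3-{[3-(benzyloxy)-4-methoxyphenyl]methoxy}propanoate | COC(=O)CCOCc1ccc(OC)c(OCc2ccccc2)c1 | intermediate
12 | 3-{[3-(benzyloxy)-4-methoxyphenyl]methoxy}propanoic acid | OC(=O)CCOCc1ccc(OC)c(OCc2ccccc2)c1 | intermediate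
13 | (S)-4-benzyloxazolidin-2-one | O=C1N[C@@H](Cc2ccccc2)CO1 | starting material
14 | mixed anhydride of 12 with pivalic acid | CC(C)(C)C(=O)OC(=O)CCOCc1ccc(OC)c(OCc2ccccc2)c1 | intermediate
15 | (S)-4-benzyl-3-(3-{[3-(benzyloxy)-4-methoxyphenyl]methoxy}propanoyl)oxazolidin-2-one | O=C1OC[C@H](Cc2ccccc2)N1C(=O)CCOCc3ccc(OC)c(OCc4ccccc4)c3 | intermediate
16 | O-trimethylsilyl ether of 17 | O=C1OC[C@H](Cc2ccccc2)N1C(=O)[C@H](COCc3ccc(OC)c(OCc4ccccc4)c3)[C@H](O[Si](C)(C)C)c5cc(OC)c(OC(=O)N(CC)CC)c(-c6cc(Br)cc(OC)c6OCc7ccccc7)c5 | intermediate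
17 | (2R,3S) anti-aldol imide | O=C1OC[C@H](Cc2ccccc2)N1C(=O)[C@H](COCc3ccc(OC)c(OCc4ccccc4)c3)[C@H](O)c5cc(OC)c(OC(=O)N(CC)CC)c(-c6cc(Br)cc(OC)c6OCc7ccccc7)c5 | intermediate
18 | (2R,3S)-3-ArA-3-hydroxy-2-(Iv-methoxymethyl)propanoic acid | OC(=O)[C@H](COCc1ccc(OC)c(OCc2ccccc2)c1)[C@H](O)c3cc(OC)c(OC(=O)N(CC)CC)c(-c4cc(Br)cc(OC)c4OCc5ccccc5)c3 | intermediate
19 | mixed isobutyl carbonic anhydride of 18 | CC(C)COC(=O)OC(=O)[C@H](COCc1ccc(OC)c(OCc2ccccc2)c1)[C@H](O)c3cc(OC)c(OC(=O)N(CC)CC)c(-c4cc(Br)cc(OC)c4OCc5ccccc5)c3 | intermediate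
20 | (3R,4S)-4-ArA-1-diazo-4-hydroxy-3-(Iv-methoxymethyl)butan-2-one | [N-]=[N+]=CC(=O)[C@H](COCc1ccc(OC)c(OCc2ccccc2)c1)[C@H](O)c3cc(OC)c(OC(=O)N(CC)CC)c(-c4cc(Br)cc(OC)c4OCc5ccccc5)c3 | intermediate
21 | (2S,3R)-2-ArA-3-(Iv-methoxymethyl)oxolan-4-one | O=C1CO[C@H](c2cc(OC)c(OC(=O)N(CC)CC)c(-c3cc(Br)cc(OC)c3OCc4ccccc4)c2)[C@H]1COCc5ccc(OC)c(OCc6ccccc6)c5 | intermediate
22 | (1S,5R,6S)-6-ArA-2-Iv-3,7-dioxabicyclo[3.3.0]octan-1-ol, C2 unassigned | COc1ccc(C2OC[C@@H]3[C@@H](c4cc(OC)c(OC(=O)N(CC)CC)c(-c5cc(Br)cc(OC)c5OCc6ccccc6)c4)OC[C@]23O)cc1OCc7ccccc7 | intermediate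
23 | (2S,3R,4S)-2-ArA-3-(hydroxymethyl)-4-(Iv-methyl)oxolan-4-ol | COc1ccc(C[C@@]2(O)CO[C@H](c3cc(OC)c(OC(=O)N(CC)CC)c(-c4cc(Br)cc(OC)c4OCc5ccccc5)c3)[C@H]2CO)cc1OCc6ccccc6 | intermediate
24 | (2S,3R,4S)-2-ArA-3-[(benzyloxy)methyl]-4-(Iv-methyl)oxolan-4-ol | COc1ccc(C[C@@]2(O)CO[C@H](c3cc(OC)c(OC(=O)N(CC)CC)c(-c4cc(Br)cc(OC)c4OCc5ccccc5)c3)[C@H]2COCc6ccccc6)cc1OCc7ccccc7 | intermediate
25 | [4-(benzyloxy)-3-methoxyphenyl]methanol | COc1cc(CO)ccc1OCc2ccccc2 | starting material
26 | 1-(benzyloxy)-4-(chloromethyl)-2-methoxybenzene | COc1cc(CCl)ccc1OCc2ccccc2 | intermediate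
27 | 4-(benzyloxy)but-2-yn-1-ol | OCC#CCOCc1ccccc1 | starting material
28 | (Z)-4-(benzyloxy)-3-iodobut-2-en-1-ol | OC/C=C(\I)COCc1ccccc1 | intermediate
29 | [4-(benzyloxy)-3-methoxybenzyl]zinc chloride | COc1cc(C[Zn]Cl)ccc1OCc2ccccc2 | intermediate
30 | (E)-4-(benzyloxy)-3-[4-(benzyloxy)-3-methoxybenzyl]but-2-en-1-ol | OC/C=C(\Cc1ccc(OCc2ccccc2)c(OC)c1)COCc3ccccc3 | intermediate
31 | {(2R,3R)-3-[(benzyloxy)methyl]-3-[4-(benzyloxy)-3-methoxybenzyl]oxiran-2-yl}methanol | OC[C@H]1O[C@@]1(COCc2ccccc2)Cc3ccc(OCc4ccccc4)c(OC)c3 | intermediate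
32 | (2S,3S)-4-(benzyloxy)-3-[4-(benzyloxy)-3-methoxybenzyl]-2-ethenylbutane-1,3-diol | OC[C@H](C=C)[C@](O)(COCc1ccccc1)Cc2ccc(OCc3ccccc3)c(OC)c2 | intermediate
33 | (4S,5S)-4-[(benzyloxy)methyl]-4-[4-(benzyloxy)-3-methoxybenzyl]-5-ethenyl-2,2-dimethyl-1,3-dioxane | C=C[C@H]1COC(C)(C)O[C@@]1(COCc2ccccc2)Cc3ccc(OCc4ccccc4)c(OC)c3 | intermediate
34 | (4S,5S)-4-[(benzyloxy)methyl]-4-[4-(benzyloxy)-3-methoxybenzyl]-2,2-dimethyl-1,3-dioxane-5-carbaldehyde | O=C[C@H]1COC(C)(C)O[C@@]1(COCc2ccccc2)Cc3ccc(OCc4ccccc4)c(OC)c3 | intermediate
35 | aryllithium from 24 (lithium at ring B position 5′, tertiary lithium alkoxide) | COc1ccc(C[C@@]2(O[Li])CO[C@H](c3cc(OC)c(OC(=O)N(CC)CC)c(-c4cc([Li])cc(OC)c4OCc5ccccc5)c3)[C@H]2COCc6ccccc6)cc1OCc7ccccc7 | intermediate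
36 | benzylic alcohol from 24 and 34 (carbinol epimers) | COc1ccc(C[C@@]2(O)CO[C@H](c3cc(OC)c(OC(=O)N(CC)CC)c(-c4cc(C(O)[C@H]5COC(C)(C)O[C@@]5(COCc6ccccc6)Cc6ccc(OCc7ccccc7)c(OC)c6)cc(OC)c4OCc5ccccc5)c3)[C@H]2COCc6ccccc6)cc1OCc7ccccc7 | intermediate
37 | tetralin with cis-fused acetonide across C2-CH2O and C3-O | COc1ccc(C[C@@]2(O)CO[C@H](c3cc(OC)c(OC(=O)N(CC)CC)c(-c4cc([C@H]5c6cc(OCc7ccccc7)c(OC)cc6C[C@]7(COCc8ccccc8)OC(C)(C)OC[C@H]57)cc(OC)c4OCc5ccccc5)c3)[C@H]2COCc6ccccc6)cc1OCc7ccccc7 | intermediate
38 | (1S,2S,3S)-tetralin diol, ring A carbamate, five benzyl ethers | COc1ccc(C[C@@]2(O)CO[C@H](c3cc(OC)c(OC(=O)N(CC)CC)c(-c4cc([C@H]5c6cc(OCc7ccccc7)c(OC)cc6C[C@@](O)(COCc7ccccc7)[C@@H]5CO)cc(OC)c4OCc5ccccc5)c3)[C@H]2COCc6ccccc6)cc1OCc7ccccc7 | intermediate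
39 | pentabenzyl ether of the target, ring A phenol free | COc1ccc(C[C@@]2(O)CO[C@H](c3cc(OC)c(O)c(-c4cc([C@H]5c6cc(OCc7ccccc7)c(OC)cc6C[C@@](O)(COCc7ccccc7)[C@@H]5CO)cc(OC)c4OCc5ccccc5)c3)[C@H]2COCc6ccccc6)cc1OCc7ccccc7 | intermediate
40 | CNP0252244.1 | COc1ccc(C[C@@]2(O)CO[C@H](c3cc(OC)c(O)c(-c4cc([C@H]5c6cc(O)c(OC)cc6C[C@@](O)(CO)[C@@H]5CO)cc(OC)c4O)c3)[C@H]2CO)cc1O | target

## Step count and risk

Total step count: 25. Longest linear sequence: 15 steps (steps 2, 3, 4, 5, 8, 9, 10, 11, 12, 13, 14, 22, 23, 24, 25).

Step 12 (key step). Most likely failure: the excited α-alkoxy ketone fragments by Norrish α-cleavage, or is quenched by energy transfer to the bromobiaryl, giving low conversion or scrambling of C3 by cleavage and recombination. The reduction that follows (step 13) carries a linked risk: the cation next to the bridgehead carbinol could undergo a 1,2-shift before hydride capture. The fallback sets out from 21 and rejoins at 23, bypassing both steps with known chemistry. Methylenation of 21 with Zn/CH2Br2/TiCl4 would give the 4-methylidene oxolane F1. Epoxidation with mCPBA on the face away from the C3 side chain would give the spiro-epoxide F2. Copper-catalysed opening at the CH2 terminus with [3-(benzyloxy)-4-methoxyphenyl]magnesium bromide would give the tertiary alcohol F3, with the former tether left as a dialkoxybenzyl ether on the primary oxygen. DDQ in wet CH2Cl2 would remove that ether to give 23.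

Step 8. Most likely failure: elimination of the arylmethoxide from the magnesium enolate, or poor facial selectivity caused by chelation of the β-oxygen. The fallback sets out from 8 and 15 and rejoins at 21. A Bu2BOTf/i-Pr2NEt syn-aldol (Evans aldol) would give the syn adduct F4 with the correct carbinol centre. The same three operations as steps 9–11 would give the syn acid F5, the syn diazoketone F6 and the cis-oxolanone F7. Equilibration at the enolisable C3 with catalytic DBU would give the trans ketone 21.

Step 11. Most likely failure: diversion of the carbenoid to an oxonium ylide at the tether oxygen followed by benzyl migration, or addition to an arene. The fallback sets out from 20 and rejoins at 21 without a carbenoid. Aqueous HBr in ether would give the bromomethyl ketone F8, and Ag2O-promoted intramolecular etherification would close the ring.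

Step 22. Most likely failure: enolisation, epimerisation or β-elimination of the α-branched aldehyde by the basic aryllithium, or incomplete exchange. The fallback sets out from 24 and 34 and rejoins at 36. Miyaura borylation of 24 (bis(pinacolato)diboron, PdCl2(dppf), KOAc) would give the aryl boronate F9, and [Rh(OH)(cod)]2-catalysed 1,2-addition to 34 in dioxane/H2O would then give 36 under nearly neutral conditions.

Step 25. Most likely failure: over-reduction, that is hydrogenolysis of the benzylic C2–O1 bond of the oxolane once ring A is a free phenol. The fallback sets out from 38 and rejoins at 40 with the order reversed. Hydrogenolysis of 38 while ring A is still carbamoylated would give the debenzylated carbamate F10, and LiAlH4 in THF at reflux would then release the last phenol.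

## Further compounds

F1 | step 12 | (2S,3R)-2-ArA-3-(Iv-methoxymethyl)-4-methylideneoxolane | C=C1CO[C@H](c2cc(OC)c(OC(=O)N(CC)CC)c(-c3cc(Br)cc(OC)c3OCc4ccccc4)c2)[C@H]1COCc5ccc(OC)c(OCc6ccccc6)c5
F2 | step 12 | spiro-epoxide of F1 (epoxide oxygen trans to the C3 side chain) | C1O[C@@]12CO[C@H](c3cc(OC)c(OC(=O)N(CC)CC)c(-c4cc(Br)cc(OC)c4OCc5ccccc5)c3)[C@H]2COCc6ccc(OC)c(OCc7ccccc7)c6
F3 | step 12 | (2S,3R,4S)-2-ArA-4-(Iv-methyl)-3-(Iv-methoxymethyl)oxolan-4-ol | COc1ccc(C[C@@]2(O)CO[C@H](c3cc(OC)c(OC(=O)N(CC)CC)c(-c4cc(Br)cc(OC)c4OCc5ccccc5)c3)[C@H]2COCc6ccc(OC)c(OCc7ccccc7)c6)cc1OCc8ccccc8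
F4 | step 8 | (2S,3S) syn-aldol imide | O=C1OC[C@H](Cc2ccccc2)N1C(=O)[C@@H](COCc3ccc(OC)c(OCc4ccccc4)c3)[C@H](O)c5cc(OC)c(OC(=O)N(CC)CC)c(-c6cc(Br)cc(OC)c6OCc7ccccc7)c5
F5 | step 8 | (2S,3S) syn β-hydroxy acid | OC(=O)[C@@H](COCc1ccc(OC)c(OCc2ccccc2)c1)[C@H](O)c3cc(OC)c(OC(=O)N(CC)CC)c(-c4cc(Br)cc(OC)c4OCc5ccccc5)c3
F6 | step 8 | syn diazoketone | [N-]=[N+]=CC(=O)[C@@H](COCc1ccc(OC)c(OCc2ccccc2)c1)[C@H](O)c3cc(OC)c(OC(=O)N(CC)CC)c(-c4cc(Br)cc(OC)c4OCc5ccccc5)c3
F7 | step 8 | cis-2-ArA-3-(Iv-methoxymethyl)oxolan-4-one | O=C1CO[C@H](c2cc(OC)c(OC(=O)N(CC)CC)c(-c3cc(Br)cc(OC)c3OCc4ccccc4)c2)[C@@H]1COCc5ccc(OC)c(OCc6ccccc6)c5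
F8 | step 11 | (3R,4S)-4-ArA-1-bromo-4-hydroxy-3-(Iv-methoxymethyl)butan-2-one | BrCC(=O)[C@H](COCc1ccc(OC)c(OCc2ccccc2)c1)[C@H](O)c3cc(OC)c(OC(=O)N(CC)CC)c(-c4cc(Br)cc(OC)c4OCc5ccccc5)c3
F9 | step 22 | pinacol boronate of 24 (boron in place of bromine) | COc1ccc(C[C@@]2(O)CO[C@H](c3cc(OC)c(OC(=O)N(CC)CC)c(-c4cc(B5OC(C)(C)C(C)(C)O5)cc(OC)c4OCc5ccccc5)c3)[C@H]2COCc6ccccc6)cc1OCc7ccccc7
F10 | step 25 | target carrying the ring A N,N-diethylcarbamate | COc1ccc(C[C@@]2(O)CO[C@H](c3cc(OC)c(OC(=O)N(CC)CC)c(-c4cc([C@H]5c6cc(O)c(OC)cc6C[C@@](O)(CO)[C@@H]5CO)cc(OC)c4O)c3)[C@H]2CO)cc1O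
A1 | alternative 1 | bis-oxolane dimer, isovanillyl mesylate | COc1ccc(C[C@@]2(O)CO[C@H](c3cc(OC)c(O)c(-c4cc([C@H]5OC[C@](O)(Cc6ccc(O)c(OC)c6)[C@@H]5CO)cc(OC)c4O)c3)[C@H]2CO)cc1OS(C)(=O)=O
A2 | alternative 1 | target as its isovanillyl mesylate | COc1ccc(C[C@@]2(O)CO[C@H](c3cc(OC)c(O)c(-c4cc([C@H]5c6cc(O)c(OC)cc6C[C@@](O)(CO)[C@@H]5CO)cc(OC)c4O)c3)[C@H]2CO)cc1OS(C)(=O)=O
A3 | alternative 2 | α-biaryl benzo-fused sultine | COc1cc2CS(=O)OC(c3cc(OC)c(OCc4ccccc4)c(-c5cc(Br)cc(OC)c5OCc6ccccc6)c3)c2cc1OCc7ccccc7
A4 | alternative 2 | methyl 2-tert-butyl-4-oxo-1,3-dioxine-6-carboxylate (chiral dioxinone) | COC(=O)C1=CC(=O)O[C@H](C(C)(C)C)O1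
A5 | alternative 2 | dioxanone-fused 1-biaryl tetralin cycloadduct | COc1cc(Br)cc(-c2cc([C@H]5c6cc(OCc8ccccc8)c(OC)cc6C[C@@]7(O[C@@H](C(C)(C)C)OC(=O)[C@H]57)C(=O)OC)cc(OC)c2OCc3ccccc3)c1OCc4ccccc4
A6 | alternative 3 | methyl 3-{4-(benzyloxy)-2-[(E)-3-(benzyloxy)prop-1-enyl]-5-methoxyphenyl}-2-oxopropanoate | COC(=O)C(=O)Cc1cc(OC)c(OCc2ccccc2)cc1/C=C/COCc3ccccc3
A7 | alternative 3 | 2′-(benzyloxy)-5′-bromo-3,3′-dimethoxybiphenyl-2-ol | COc1cc(Br)cc(-c2cccc(OC)c2O)c1OCc3ccccc3
A8 | alternative 3 | 1-biaryl-3-hydroxytetralin-3-carboxylate | COc1cc(Br)cc(-c2cc([C@H]5c6cc(OCc7ccccc7)c(OC)cc6C[C@@](O)(C(=O)OC)[C@@H]5COCc8ccccc8)cc(OC)c2O)c1OCc9ccccc9
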